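The flask beside yours is the same recipe with 2.80 equiv of coupling partner, so whatever you carry from this flask should also serve that one.

solid substrate 0.20 M; coupling partner 0.700 equiv; protic impurity 0.0600 M; time 40 min

    starting material + coupling partner ⇌ product (K1 = 4.5 M⁻¹, k1 = 0.039 M⁻¹ s⁻¹)
    solid substrate ⇌ starting material, rate k2*(cs2 - [starting material]) while solid is left; crystals form when [starting material] > cs2 (cs2 = 12 mM, k2 = 0.011 s⁻¹)
    starting material + protic impurity → quenched substrate (k3 = 0.028 M⁻¹ s⁻¹)

- part of the solid substrate that has turned into other species by 40 min (what has only dissolved does not count)
- the product standing at 40 min, as a percentage of the solid substrate charged

- given per volume of solution although it is solid: solid substrate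
- at the start none of the solid substrate is in solution
- what has only dissolved of solid substrate counts as not reacted
- run time (flask): 40 min

This flask is a slurry when you take over, and the question is how much product it can hold. Dissolving has a time constant of 1.52 min, and at the charged 0.140 M of coupling partner, forward coupling alone gives starting material a half-life of 2.12 min. Both are far shorter than the 40 min run, so I take the solution as near its solubility of 12 mM and the coupling as near equilibrium. Go round twice:

first round: equilibrium constant × solubility × coupling partner charged = 7.56 mM

second round: equilibrium constant × solubility × (coupling partner charged − first answer) = 7.15 mM

Call this the product ceiling: the product in equilibrium with a saturated solution and the coupling partner left free. It is 3.58% of the charge, a case of thermodynamic control. Even with the protic impurity fully spent, about 0.121 M stays solid. Don't wait for more product, and don't add coupling partner unless you want a new ceiling. My reckoning stops here and gives no conversion.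

The forecast gives 18% converted and 3.3% of product, lower than my ceiling, with dissolved substrate that “stays just below its 12 mM solubility”.

The simulation gives 18.2% converted and 3.32% of product in this flask at 40 min, below the ceiling, with quenched substrate at 14.9%. At 40.0 min the quench uses starting material at 0.16 times the forward rate of coupling, whose half-life on starting material was 2.2 min at 9.68 min, far shorter than the run. Left ten times as long, to 400 min, this flask holds 3.59% of product, about the ceiling. The neighbour with 2.80 equiv holds 13.2% at 40 min, below its ceiling of 14.3%.

The numbers of this flask are invented; the rest is arithmetic.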